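## Structural features

The target is methyl (1R,3S,5S,6S,7S,10R)-1β,3β-dihydroxy-6α-{[2-(hydroxymethyl)prop-2-enoyl]oxy}eudesma-4(15),11(13)-dien-12-oate, a 6,12-seco-eudesmanolide. It is a trans-fused decalin (ring A: C1–C2–C3–C4–C5–C10; ring B: C5–C6–C7–C8–C9–C10) with the angular methyl C14 on quaternary C10. Ring A carries equatorial hydroxyls at C1 (β, neopentyl) and C3 (β, allylic) and the exocyclic C4=C15 methylene. Ring B carries the equatorial 6α-acyloxy group and the equatorial 7β-C11(=C13H2)CO2Me unit. Of the six stereocentres, C10/C1 are adjacent, C5/C6/C7 form a contiguous triad and C3 stands alone; all ring substituents are equatorial, so substrate control is favourable once C10 is fixed. Fragile groups are the two α-substituted acrylates (one with a free primary allylic OH), the γ-related O6/C12 pair (a free 6-OH can lactonize onto C12), and any β-hydroxy ketone on the way to the 1,3-diol. The real difficulty is the quaternary C10 flanked by C1–O on a trans ring fusion, the C5–C6–C7 triad, and a ring-A oxidation pattern (O at C1 and C3, sp2 carbon at C4) that enone annulations do not deliver. The key step exploits that C1, C2, C3, C4, C5 and C10 map atom for atom onto 2-methoxy-5-methyl-1,4-benzoquinone: carbonyls at C1 and C4, enol ether at C3, and the H-bearing C5 and methyl-bearing C10 as its only reactive dienophile carbons.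

## Logic of the disconnections

28 ⇒ 23 (through 27, 26, 25, 24). Cut: the C1–H and C3–H bonds made by hydride, and two O–Si bonds. Both carbinol carbons go back to the carbonyl level, C1 as ketone and C3 as the methyl enol ether of one vinylogous ester. Both alcohols are equatorial on a rigid trans-decalin and are what hydride attack anti to the angular methyl (C1) and along the axial path (C3) should give. Gain: two stereocentres vanish and ring A of 23 has neither a hydroxyl nor an acidic hydrogen, so it needs no protecting group. Demand: C1 is reduced first and its oxygen held as a silyl ether while the enol ether is hydrolysed; both borohydride reductions must spare two acrylates.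

23 ⇒ 18 + 21. Cut: the O6–C(=O) ester bond. The 2-(hydroxymethyl)acrylate is the most fragile unit and is attached when 6-OH is the only hydroxyl present. Gain: convergence; 21 comes from 19 through 20. Demand: acylation of a hindered equatorial alcohol must outrun its lactonization onto C12.

18 ⇒ 13 (through 17, 15). Cut: C11=C13 (and O6–Si). The acrylate is made from a CH2CO2Me side chain by ester-enolate aminomethylation and elimination, so the diene needs only an acetate arm. Demand: the ester enolate must be the only enolate, which holds because ring A of 13 has no acidic C–H.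

13 ⇒ 12. Cut: C4=C15. The C4 carbonyl first activates the dienophile and then allows C5 to be epimerized; only afterwards is it turned into the methylene. Demand: a non-basic methylenation that selects C4=O over the hindered vinylogous-ester carbonyl C1=O.

12 ⇒ 10 (through 11). Cut: C7–H and C8–H; reset C5–H. The cycloadduct is necessarily cis-fused and unsaturated at C7=C8. C5 is corrected by enolization towards C4, C7 by hydrogenation anti to the angular methyl. Demand: epimerization without β-elimination of O6; hydrogenation must spare C2=C3.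

10 ⇒ 2 + 9 (key). Cut: C5–C6 and C9–C10. In one sentence: a chelate-controlled, enantioselective Diels–Alder reaction between 2 and 9 builds ring B onto a quinone that already is ring A. Gain: ring B, the quaternary C10, C6 and (latently) C5 in one step from two achiral pieces of 8 and 7 skeletal carbons. Demand: reaction at the methyl-bearing double bond only, C9 to C10 orientation, endo approach, and one enantioface.

9 ⇒ 8 ⇒ 4 + 5; 4 ⇒ 3. Cut: O–Si, then C7–C11 (α-alkylation of a metallated azadiene), then C=N. Demand: α- rather than γ-alkylation, and the (1E) dienol ether.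

2 ⇒ 1. Cut: the C4=O bond (oxidative dearomatization of a phenol with a free para position).

## Other disconnections considered

Alternative 1: Robinson annulation on a chiral-pool ring B (the first idea). Cut: C1–C10 and C4–C5. Forward key step: Michael addition of the C10 enolate of cyclohexanone A1 to an enone partner, then aldol condensation, to give octalone A2. Grounds against: axial attack on the enolate of A1 should place the new C10–C1 bond cis to the C7 substituent, which is the wrong C10 epimer, so an auxiliary detour would be needed. A2 also has oxygen only at C3 and an endocyclic 4-ene. The 1β-OH next to the quaternary carbon, O6, the shift to the 4(15)-ene and the C12 oxidation would each be a separate late oxidation, whereas the chosen quinone supplies C1, C3 and C4 at the right oxidation level from the start.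

Alternative 2: biomimetic transannular cyclization. Cut: C5–C10. Forward key step: epoxidation of the 1(10)-alkene of germacranolide A3 to A4, then acid- or Ti(III)-mediated opening with participation of the 4,5-alkene, to give eudesmanolide A5 (1β-OH, 10β-methyl, 5α-H and 4(15)-ene in one event). Grounds against: A3 is itself a natural product, so this is a partial synthesis unless a macrocyclization precedes it. A5 is the closed lactone, and opening an α-methylene-γ-lactone to the methyl ester invites conjugate addition to the methylene and reclosure by the freed 6-OH. The C3 oxygen would rest on an allylic oxidation whose facial outcome the plan does not control, and three hydroxyls would have to be told apart before O6 acylation. The chosen route never forms the lactone and has a single free hydroxyl when O6 is acylated.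

Alternative 3: ring B by intramolecular 2-(methoxycarbonyl)allylation. Cut: C6–C7. Forward key step: Barbier/Nozaki–Hiyama-type cyclization (Zn, In or Cr(II)) of aldehyde–allyl bromide A6 to hydroxy ester A7, creating O6–H, C7–H and the acrylate at once. Grounds against: A6 is a fully substituted ring A whose four stereocentres (C1, C3, C5, C10) must be set first without help from ring B, so the difficulty is only moved. Through a six-membered cyclic transition state the readily made (Z)-bromide puts C8 axial and should favour the 6,7-cis product, whereas the target is 6,7-trans.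

Key step: step 5

Assumption 1: eudesmane numbering (C14 = angular methyl, C15 = methylene carbon on C4, C13 = methylene carbon on C11) and α/β descriptors (β = face of C14) are used for all bicyclic compounds; TBS = tert-butyldimethylsilyl.
Assumption 2: the (S)-BINOL ligand is taken to give the enantiomer drawn for 10; if the sense of induction is the opposite, the (R)-ligand is used with no other change.

## Steps

Step 1
Reactants: 1 2-methoxy-5-methylphenol
Product: 2 2-methoxy-5-methyl-1,4-benzoquinone
Conditions: ON(SO3K)2 (2.2 equiv), KH2PO4, H2O/acetone, rt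
Reagents that add atoms: potassium nitrosodisulfonate, [K+].[K+].[O]N(S(=O)(=O)[O-])S(=O)(=O)[O-]
Why: Teuber oxidation of a phenol with a free para position to the p-quinone; this dearomatization turns a flat cresol ring into the future ring A with oxygen at C1, C3 and C4, the methyl at C10 and H at C5.

Step 2
Reactants: 3 (E)-but-2-enal
Product: 4 (1E,2E)-N-cyclohexylbut-2-en-1-imine
Conditions: cyclohexylamine, 4 Å MS, Et2O, 0 °C → rt
Reagents that add atoms: cyclohexylamine, NC1CCCCC1
Why: Imine condensation; the cyclohexylimine is the precursor of the metallated azadiene needed for α-alkylation.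

Step 3
Reactants: 4 (1E,2E)-N-cyclohexylbut-2-en-1-imine; 5 methyl bromoacetate
Product: 8 methyl 3-formylpent-4-enoate (racemic), via lithiated imine 6 (not isolated), via alkylated imine 7 (not isolated)
Conditions: LDA, THF, −78 °C; then 5, −78 → −20 °C; then AcOH/NaOAc/H2O, 0 °C
Reagents that add atoms: water, O; lithium diisopropylamide, [Li+].CC(C)[N-]C(C)C (its lithium is carried by intermediate 6 only)
Why: Stork metalloenamine alkylation: the 1-azapentadienyl anion should be alkylated at its α-carbon by the primary bromide, forming C7–C11; buffered hydrolysis frees the aldehyde. The stereocentre is racemic and is erased in step 4, and any conjugated enal isomer converges to the same diene.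

Step 4
Reactants: 8 methyl 3-formylpent-4-enoate
Product: 9 methyl (3E)-3-{[(tert-butyldimethylsilyl)oxy]methylidene}pent-4-enoate
Conditions: TBSOTf, Et3N, Et2O, 0 °C → rt
Reagents that add atoms: tert-butyldimethylsilyl trifluoromethanesulfonate, CC(C)(C)[Si](C)(C)OS(=O)(=O)C(F)(F)F
Why: Soft enolization: O-silylation followed by loss of the doubly activated α-H gives the conjugated dienol silyl ether. The (E) isomer (OTBS trans to the vinyl group) should prevail because the (Z) isomer has 1,3-strain between OTBS and vinyl, and only (E) can adopt the s-cis geometry needed in step 5.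

Step 5
Reactants: 2 2-methoxy-5-methyl-1,4-benzoquinone; 9 methyl (3E)-3-{[(tert-butyldimethylsilyl)oxy]methylidene}pent-4-enoate
Product: 10 methyl 6α-TBSO-3-methoxy-1,4-dioxo-13,15-dinor-5β-eudesma-2,7-dien-12-oate (cis-fused)
Conditions: (S)-BINOL–TiCl2(OiPr)2 (20 mol %), toluene, −40 → −20 °C
Reagents that add atoms: none
Why: The step is a concerted, asynchronous [4π+2π] cycloaddition in which the Ti(IV)–BINOL Lewis acid sits as a five-membered chelate between the C4 carbonyl oxygen and the C3 methoxy oxygen of 2, so that C5=C10 is activated through C4=O and C10 becomes the electrophilic β-carbon. The closest known reaction type is the Ti–BINOL-catalysed enantioselective Diels–Alder reaction of 2-alkoxy-1,4-benzoquinones with 1-oxygenated dienes, together with the classical addition of dienes to the methyl-bearing double bond of this quinone class. Ring B (C5–C6–C7–C8–C9–C10) is closed by intermolecular cycloaddition, suprafacial on both partners, forming C5–C6 and C9–C10. The absolute configuration of quaternary C10 follows from the enantioface of C5=C10 left open by the C2-symmetric BINOL pocket around the chelated quinone. Suprafacial addition places H5 cis to the C10 methyl (cis fusion), which step 6 corrects. The endo transition state with the (1E)-diene places the silyloxy group cis to C4 and hence anti to the angular methyl, which is the 6α configuration of the target. The C2=C3 bond is a deactivated vinylogous ester, so only C5=C10 reacts; the silyloxy group puts the largest HOMO coefficient on C9, which bonds to C10, and this orientation needs the chelating acid because a monodentate acid on the more basic C1=O would favour the opposite orientation. The methyl ester and the silyl dienol ether of 9 should tolerate the substoichiometric Lewis acid at low temperature.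

Step 6
Reactants: 10 methyl 6α-TBSO-3-methoxy-1,4-dioxo-13,15-dinor-5β-eudesma-2,7-dien-12-oate
Product: 11 methyl 6α-TBSO-3-methoxy-1,4-dioxo-13,15-dinor-5α-eudesma-2,7-dien-12-oate (trans-fused)
Conditions: DBU (0.2 equiv), CH2Cl2, 0 °C
Reagents that add atoms: none
Why: Base-catalysed epimerization through the C4 enolate, the classical cis-to-trans isomerization of quinone cycloadducts; C5–H is the only enolizable position of ring A because C10 is quaternary. The trans isomer should be favoured because both ring-A bonds at the fusion and the 6α-silyloxy group become equatorial on ring B; a weak base and low temperature are chosen to keep the β-silyloxy group from E1cB loss.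

Step 7
Reactants: 11 methyl 6α-TBSO-3-methoxy-1,4-dioxo-13,15-dinor-5α-eudesma-2,7-dien-12-oate
Product: 12 methyl 6α-TBSO-3-methoxy-1,4-dioxo-13,15-dinor-5α,7α-H-eudesm-2-en-12-oate
Conditions: H2 (1 atm), 5% Pd/C, EtOAc, rt
Reagents that add atoms: none
Why: Heterogeneous hydrogenation of the isolated trisubstituted C7=C8 bond. On the rigid trans-fused scaffold the β face is screened by the axial C10 methyl (1,3 to C8), so hydrogen should add from the α face, giving H7α and the equatorial 7β-CH2CO2Me; the push–pull C2=C3 bond is much less reactive.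

Step 8
Reactants: 12 methyl 6α-TBSO-3-methoxy-1,4-dioxo-13,15-dinor-5α,7α-H-eudesm-2-en-12-oate
Product: 13 methyl 6α-TBSO-3-methoxy-1-oxo-13-noreudesma-2,4(15)-dien-12-oate
Conditions: Zn, CH2Br2, TiCl4, THF/CH2Cl2, 0 °C → rt
Reagents that add atoms: dibromomethane, BrCBr
Why: Takai–Lombardo methylenation; the reagent is non-basic, so C5 is not enolized and O6 is not eliminated. It should select the C4 ketone because C1=O is a hindered vinylogous-ester carbonyl and C12 is an ester.

Step 9
Reactants: 13 methyl 6α-TBSO-3-methoxy-1-oxo-13-noreudesma-2,4(15)-dien-12-oate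
Product: 15 methyl 13-(dimethylamino)-6α-TBSO-3-methoxy-1-oxoeudesma-2,4(15)-dien-12-oate (C11 epimers), via lithium enolate 14 (not isolated)
Conditions: LDA, THF, −78 °C; then CH2=NMe2+ I−, −78 °C → rt
Reagents that add atoms: N,N-dimethylmethyleneiminium iodide, C=[N+](C)C.[I-]; lithium diisopropylamide, [Li+].CC(C)[N-]C(C)C (its lithium is carried by intermediate 14 only)
Why: Mannich aminomethylation of the ester enolate. The C11 hydrogens are the only acidic ones in 13 (the C1 ketone has no α-hydrogen: C10 is quaternary and C2 vinylic), and the new C11 stereocentre is removed in step 10.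

Step 10
Reactants: 15 methyl 13-(dimethylamino)-6α-TBSO-3-methoxy-1-oxoeudesma-2,4(15)-dien-12-oate
Product: 17 methyl 6α-TBSO-3-methoxy-1-oxoeudesma-2,4(15),11(13)-trien-12-oate, via ammonium iodide 16 (not isolated)
Conditions: MeI, CH2Cl2/MeOH, rt; then NaHCO3 (aq), CH2Cl2, rt
Reagents that add atoms: iodomethane, CI (its methyl group is carried by intermediate 16 only)
Why: N-Quaternization followed by mild-base E1cB elimination of the β-ammonium ester gives the C11=C13 methylene; this is the standard α-methylenation sequence and touches nothing else in the molecule.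

Step 11
Reactants: 17 methyl 6α-TBSO-3-methoxy-1-oxoeudesma-2,4(15),11(13)-trien-12-oate
Product: 18 methyl 6α-hydroxy-3-methoxy-1-oxoeudesma-2,4(15),11(13)-trien-12-oate
Conditions: HF·pyridine, pyridine/THF, 0 °C → rt
Reagents that add atoms: none
Why: Fluoride-mediated cleavage of the only silyl ether under non-basic conditions, so that no alkoxide forms that could lactonize onto C12 or add to the acrylate; the vinylogous ester is stable to the anhydrous reagent.

Step 12
Reactants: 19 methyl 2-(hydroxymethyl)prop-2-enoate
Product: 20 methyl 2-{[(tert-butyldimethylsilyl)oxy]methyl}prop-2-enoate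
Conditions: TBSCl, imidazole, CH2Cl2, 0 °C → rt
Reagents that add atoms: tert-butyldimethylsilyl chloride, CC(C)(C)[Si](C)(C)Cl
Why: Standard silylation of a primary allylic alcohol.

Step 13
Reactants: 20 methyl 2-{[(tert-butyldimethylsilyl)oxy]methyl}prop-2-enoate
Product: 21 2-{[(tert-butyldimethylsilyl)oxy]methyl}prop-2-enoic acid
Conditions: LiOH, THF/H2O, 0 °C; then 1 M HCl to pH 4
Reagents that add atoms: lithium hydroxide, [Li+].[OH-]
Why: Saponification of the methyl ester; the silyl ether is stable to aqueous hydroxide and to brief cold acidification.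

Step 14
Reactants: 18 methyl 6α-hydroxy-3-methoxy-1-oxoeudesma-2,4(15),11(13)-trien-12-oate; 21 2-{[(tert-butyldimethylsilyl)oxy]methyl}prop-2-enoic acid
Product: 23 methyl 6α-({2-[(TBS-oxy)methyl]prop-2-enoyl}oxy)-3-methoxy-1-oxoeudesma-2,4(15),11(13)-trien-12-oate, via mixed anhydride 22 (not isolated)
Conditions: 2,4,6-Cl3C6H2COCl, Et3N, toluene, rt; then 18, DMAP, rt
Reagents that add atoms: 2,4,6-trichlorobenzoyl chloride, O=C(Cl)c1c(Cl)cc(Cl)cc1Cl (its acyl group is carried by intermediate 22 only)
Why: Yamaguchi esterification; the acylpyridinium formed from the mixed anhydride acylates the hindered equatorial 6-OH, which is the only hydroxyl in 18 because ring A is still at the carbonyl and enol-ether level.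

Step 15
Reactants: 23 methyl 6α-({2-[(TBS-oxy)methyl]prop-2-enoyl}oxy)-3-methoxy-1-oxoeudesma-2,4(15),11(13)-trien-12-oate
Product: 24 methyl 6α-({2-[(TBS-oxy)methyl]prop-2-enoyl}oxy)-1β-hydroxy-3-methoxyeudesma-2,4(15),11(13)-trien-12-oate
Conditions: NaBH4, CeCl3·7H2O, MeOH/THF, −40 → −20 °C; NaHCO3 quench
Reagents that add atoms: none
Why: Luche 1,2-reduction of the vinylogous-ester carbonyl. Hydride should attack C1 anti to the adjacent angular methyl, giving the 1β (equatorial) alcohol as in the reduction of related 1-oxo-10-methyldecalins; the hard cerium-modified borohydride at low temperature should leave the acrylate esters alone, and the neutral quench protects the acid-labile allylic alcohol.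

Step 16
Reactants: 24 methyl 6α-({2-[(TBS-oxy)methyl]prop-2-enoyl}oxy)-1β-hydroxy-3-methoxyeudesma-2,4(15),11(13)-trien-12-oate
Product: 25 methyl 1β-TBSO-6α-({2-[(TBS-oxy)methyl]prop-2-enoyl}oxy)-3-methoxyeudesma-2,4(15),11(13)-trien-12-oate
Conditions: TBSOTf, 2,6-lutidine, CH2Cl2, −78 °C
Reagents that add atoms: tert-butyldimethylsilyl trifluoromethanesulfonate, CC(C)(C)[Si](C)(C)OS(=O)(=O)C(F)(F)F
Why: Silylation of the neopentyl secondary alcohol; capping O1 blocks its ionization or β-elimination (Stork–Danheiser-type transposition) in the next step.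

Step 17
Reactants: 25 methyl 1β-TBSO-6α-({2-[(TBS-oxy)methyl]prop-2-enoyl}oxy)-3-methoxyeudesma-2,4(15),11(13)-trien-12-oate
Product: 26 methyl 1β-TBSO-6α-({2-[(TBS-oxy)methyl]prop-2-enoyl}oxy)-3-oxoeudesma-4(15),11(13)-dien-12-oate
Conditions: oxalic acid (0.1 M aq), THF, 0 °C
Reagents that add atoms: water, O
Why: Mild hydrolysis of the 2-methoxy-1,3-diene: protonation at C2 gives the C3 oxocarbenium ion (stabilized by OMe and by C4=C15), and water then delivers the 3-ketone with the exocyclic methylene intact. Under this weak acid the β-silyloxy group and both silyl ethers should survive.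

Step 18
Reactants: 26 methyl 1β-TBSO-6α-({2-[(TBS-oxy)methyl]prop-2-enoyl}oxy)-3-oxoeudesma-4(15),11(13)-dien-12-oate
Product: 27 methyl 1β-TBSO-3β-hydroxy-6α-({2-[(TBS-oxy)methyl]prop-2-enoyl}oxy)eudesma-4(15),11(13)-dien-12-oate
Conditions: NaBH4, CeCl3·7H2O, MeOH, −78 °C
Reagents that add atoms: none
Why: Luche 1,2-reduction of the exo-methylene enone; axial hydride attack from the α face (only axial hydrogens at C1 and C5 on that face) should give the equatorial 3β-alcohol, and the acrylates are not reduced under these conditions.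

Step 19
Reactants: 27 methyl 1β-TBSO-3β-hydroxy-6α-({2-[(TBS-oxy)methyl]prop-2-enoyl}oxy)eudesma-4(15),11(13)-dien-12-oate
Product: 28 methyl (1R,3S,5S,6S,7S,10R)-1β,3β-dihydroxy-6α-{[2-(hydroxymethyl)prop-2-enoyl]oxy}eudesma-4(15),11(13)-dien-12-oate
Conditions: HF·pyridine, pyridine/THF, 0 °C → rt
Reagents that add atoms: none
Why: Global desilylation of the primary allylic and the secondary C1 silyl ethers under buffered, non-basic fluoride conditions that the acrylates, the allylic alcohol and the O6 ester tolerate; O6 stays acylated, so no lactonization is possible.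

## Compound list

1 | 2-methoxy-5-methylphenol | COc1ccc(C)cc1O | starting material
2 | 2-methoxy-5-methyl-1,4-benzoquinone | COC1=CC(=O)C(C)=CC1=O | intermediate
3 | (E)-but-2-enal | C/C=C/C=O | starting material
4 | (1E,2E)-N-cyclohexylbut-2-en-1-imine | C/C=C/C=N/C1CCCCC1 | intermediate
5 | methyl bromoacetate | COC(=O)CBr | starting material
6 | lithium N-(buta-1,3-dien-1-yl)-N-cyclohexylamide (lithiated imine) | C=CC=CN([Li])C1CCCCC1 | intermediate
7 | methyl 3-[(cyclohexylimino)methyl]pent-4-enoate (racemic) | COC(=O)CC(C=C)C=NC1CCCCC1 | intermediate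
8 | methyl 3-formylpent-4-enoate (racemic) | COC(=O)CC(C=C)C=O | intermediate
9 | methyl (3E)-3-{[(tert-butyldimethylsilyl)oxy]methylidene}pent-4-enoate | C=C/C(CC(=O)OC)=C/O[Si](C)(C)C(C)(C)C | intermediate
10 | methyl 6α-[(tert-butyldimethylsilyl)oxy]-3-methoxy-1,4-dioxo-13,15-dinor-5β-eudesma-2,7-dien-12-oate (cis-fused) | CC(C)(C)[Si](C)(C)O[C@@H]1[C@@H]2C(=O)C(OC)=CC(=O)[C@]2(C)CC=C1CC(=O)OC | intermediate
11 | methyl 6α-[(tert-butyldimethylsilyl)oxy]-3-methoxy-1,4-dioxo-13,15-dinor-5α-eudesma-2,7-dien-12-oate (trans-fused) | CC(C)(C)[Si](C)(C)O[C@@H]1[C@H]2C(=O)C(OC)=CC(=O)[C@]2(C)CC=C1CC(=O)OC | intermediate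
12 | methyl 6α-[(tert-butyldimethylsilyl)oxy]-3-methoxy-1,4-dioxo-13,15-dinor-5α,7α-H-eudesm-2-en-12-oate | CC(C)(C)[Si](C)(C)O[C@@H]1[C@H]2C(=O)C(OC)=CC(=O)[C@]2(C)CC[C@H]1CC(=O)OC | intermediate
13 | methyl 6α-[(tert-butyldimethylsilyl)oxy]-3-methoxy-1-oxo-13-noreudesma-2,4(15)-dien-12-oate | CC(C)(C)[Si](C)(C)O[C@@H]1[C@H]2C(=C)C(OC)=CC(=O)[C@]2(C)CC[C@H]1CC(=O)OC | intermediate
14 | lithium enolate of 13 (C11=C12(OLi)OMe) | CC(C)(C)[Si](C)(C)O[C@@H]1[C@H]2C(=C)C(OC)=CC(=O)[C@]2(C)CC[C@H]1C=C(O[Li])OC | intermediate
15 | methyl 13-(dimethylamino)-6α-[(tert-butyldimethylsilyl)oxy]-3-methoxy-1-oxoeudesma-2,4(15)-dien-12-oate (C11 epimers) | CC(C)(C)[Si](C)(C)O[C@@H]1[C@H]2C(=C)C(OC)=CC(=O)[C@]2(C)CC[C@H]1C(CN(C)C)C(=O)OC | intermediate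
16 | N,N,N-trimethylammonium iodide of 15 (C11 epimers) | CC(C)(C)[Si](C)(C)O[C@@H]1[C@H]2C(=C)C(OC)=CC(=O)[C@]2(C)CC[C@H]1C(C[N+](C)(C)C)C(=O)OC.[I-] | intermediate
17 | methyl 6α-[(tert-butyldimethylsilyl)oxy]-3-methoxy-1-oxoeudesma-2,4(15),11(13)-trien-12-oate | CC(C)(C)[Si](C)(C)O[C@@H]1[C@H]2C(=C)C(OC)=CC(=O)[C@]2(C)CC[C@H]1C(=C)C(=O)OC | intermediate
18 | methyl 6α-hydroxy-3-methoxy-1-oxoeudesma-2,4(15),11(13)-trien-12-oate | O[C@@H]1[C@H]2C(=C)C(OC)=CC(=O)[C@]2(C)CC[C@H]1C(=C)C(=O)OC | intermediate
19 | methyl 2-(hydroxymethyl)prop-2-enoate | C=C(CO)C(=O)OC | starting material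
20 | methyl 2-{[(tert-butyldimethylsilyl)oxy]methyl}prop-2-enoate | C=C(CO[Si](C)(C)C(C)(C)C)C(=O)OC | intermediate
21 | 2-{[(tert-butyldimethylsilyl)oxy]methyl}prop-2-enoic acid | C=C(CO[Si](C)(C)C(C)(C)C)C(=O)O | intermediate
22 | 2-{[(tert-butyldimethylsilyl)oxy]methyl}prop-2-enoic 2,4,6-trichlorobenzoic anhydride | C=C(CO[Si](C)(C)C(C)(C)C)C(=O)OC(=O)c1c(Cl)cc(Cl)cc1Cl | intermediate
23 | methyl 6α-({2-[(tert-butyldimethylsilyloxy)methyl]prop-2-enoyl}oxy)-3-methoxy-1-oxoeudesma-2,4(15),11(13)-trien-12-oate | C=C(CO[Si](C)(C)C(C)(C)C)C(=O)O[C@@H]1[C@H]2C(=C)C(OC)=CC(=O)[C@]2(C)CC[C@H]1C(=C)C(=O)OC | intermediate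
24 | methyl 6α-({2-[(tert-butyldimethylsilyloxy)methyl]prop-2-enoyl}oxy)-1β-hydroxy-3-methoxyeudesma-2,4(15),11(13)-trien-12-oate | C=C(CO[Si](C)(C)C(C)(C)C)C(=O)O[C@@H]1[C@H]2C(=C)C(OC)=C[C@@H](O)[C@]2(C)CC[C@H]1C(=C)C(=O)OC | intermediate
25 | methyl 1β-[(tert-butyldimethylsilyl)oxy]-6α-({2-[(tert-butyldimethylsilyloxy)methyl]prop-2-enoyl}oxy)-3-methoxyeudesma-2,4(15),11(13)-trien-12-oate | C=C(CO[Si](C)(C)C(C)(C)C)C(=O)O[C@@H]1[C@H]2C(=C)C(OC)=C[C@@H](O[Si](C)(C)C(C)(C)C)[C@]2(C)CC[C@H]1C(=C)C(=O)OC | intermediate
26 | methyl 1β-[(tert-butyldimethylsilyl)oxy]-6α-({2-[(tert-butyldimethylsilyloxy)methyl]prop-2-enoyl}oxy)-3-oxoeudesma-4(15),11(13)-dien-12-oate | C=C(CO[Si](C)(C)C(C)(C)C)C(=O)O[C@@H]1[C@H]2C(=C)C(=O)C[C@@H](O[Si](C)(C)C(C)(C)C)[C@]2(C)CC[C@H]1C(=C)C(=O)OC | intermediate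
27 | methyl 1β-[(tert-butyldimethylsilyl)oxy]-3β-hydroxy-6α-({2-[(tert-butyldimethylsilyloxy)methyl]prop-2-enoyl}oxy)eudesma-4(15),11(13)-dien-12-oate | C=C(CO[Si](C)(C)C(C)(C)C)C(=O)O[C@@H]1[C@H]2C(=C)[C@@H](O)C[C@@H](O[Si](C)(C)C(C)(C)C)[C@]2(C)CC[C@H]1C(=C)C(=O)OC | intermediate
28 | methyl (1R,3S,5S,6S,7S,10R)-1β,3β-dihydroxy-6α-{[2-(hydroxymethyl)prop-2-enoyl]oxy}eudesma-4(15),11(13)-dien-12-oate | C=C(CO)C(=O)O[C@@H]1[C@H]2C(=C)[C@@H](O)C[C@@H](O)[C@]2(C)CC[C@H]1C(=C)C(=O)OC | target

## Step count and least certain steps

Total step count: 19. Longest linear sequence: 16 steps (3 → 4 → 8 → 9 → 10 → 11 → 12 → 13 → 15 → 17 → 18 → 23 → 24 → 25 → 26 → 27 → 28; steps 2–11 and 14–19).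

Step 5 (key step). Most likely failures: stepwise Mukaiyama–Michael addition with silyl transfer or loss of the dienol silyl ether in place of cycloaddition; reversal of orientation if part of the Lewis acid binds C1=O in a monodentate way; insufficient enantioface discrimination by the chelate. Fallback: the uncatalysed thermal cycloaddition of 2 and 9 (toluene, 60–80 °C), whose orientation is governed by the more electron-poor C4 carbonyl, gives the racemic cis adduct, that is 10 together with its enantiomer, the ent-cis adduct F1. The conditions of step 6 convert the pair into 11 and its enantiomer, the ent-trans adduct F2, which are separated by preparative chromatography on a chiral stationary phase. The route is rejoined at 11.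

Step 6. Most likely failure: E1cB loss of silanol from the C4 enolate (O6 is β to C4=O and allylic), or an equilibrium that does not favour the trans fusion enough. Fallback, kinetic instead of thermodynamic control: from 10, TMSOTf/Et3N gives the cross-conjugated C4 trimethylsilyl dienol ether F3 without a free enolate. Low-temperature protodesilylation (TBAF/AcOH, −78 °C) should protonate C5 from the α face, anti to the C10 methyl, and give 11.

Step 7. Most likely failure: delivery of hydrogen to the β face of C7=C8 (wrong C7 epimer), competing reduction of the C2=C3 enedione bond, or hydrogenolysis of the allylic C6–O bond. Fallback, hydroxyl-directed homogeneous hydrogenation: from 11, HF·pyridine gives the allylic alcohol F4. [Ir(cod)(py)(PCy3)]PF6/H2 in CH2Cl2 should deliver hydrogen syn to the 6α-hydroxyl (α face) without reducing the enedione, giving the saturated alcohol F5. TBSOTf/2,6-lutidine then returns to 12.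

Step 14. Most likely failure: slow acylation of the hindered 6-OH, which gives time for lactonization onto C12 or for side reactions of the activated acrylic acid. Fallback, building the acyl group on O6: from 18, diethylphosphonoacetic acid/DCC/DMAP gives the phosphonoacetate F6. Aqueous formaldehyde/K2CO3 (hydroxymethylation, then Horner–Wadsworth–Emmons olefination) gives the free hydroxymethylacrylate F7, and TBSCl/imidazole returns to 23.

Step 15. Most likely failure: conjugate reduction of the acrylates during the slower reduction of the vinylogous-ester carbonyl, or ionization of the new allylic alcohol on work-up with loss of O1. Fallback, masking both acrylates as amine adducts: from 23, Me2NH in THF gives the bis(β-dimethylamino) ester F8. NaBH4/CeCl3 then gives the 1β-alcohol F9. MeI followed by NaHCO3, through the bis(trimethylammonium) diiodide F10, regenerates both methylene groups and gives 24.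

## Further compounds

F1 | step 5 | enantiomer of 10 (ent-cis adduct) | CC(C)(C)[Si](C)(C)O[C@H]1[C@H]2C(=O)C(OC)=CC(=O)[C@@]2(C)CC=C1CC(=O)OC
F2 | step 5 | enantiomer of 11 (ent-trans adduct) | CC(C)(C)[Si](C)(C)O[C@H]1[C@@H]2C(=O)C(OC)=CC(=O)[C@@]2(C)CC=C1CC(=O)OC
F3 | step 6 | methyl 6α-[(tert-butyldimethylsilyl)oxy]-3-methoxy-1-oxo-4-[(trimethylsilyl)oxy]-13,15-dinoreudesma-2,4,7-trien-12-oate | CC(C)(C)[Si](C)(C)O[C@@H]1C2=C(O[Si](C)(C)C)C(OC)=CC(=O)[C@]2(C)CC=C1CC(=O)OC
F4 | step 7 | methyl 6α-hydroxy-3-methoxy-1,4-dioxo-13,15-dinor-5α-eudesma-2,7-dien-12-oate | O[C@@H]1[C@H]2C(=O)C(OC)=CC(=O)[C@]2(C)CC=C1CC(=O)OC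
F5 | step 7 | methyl 6α-hydroxy-3-methoxy-1,4-dioxo-13,15-dinor-5α,7α-H-eudesm-2-en-12-oate | O[C@@H]1[C@H]2C(=O)C(OC)=CC(=O)[C@]2(C)CC[C@H]1CC(=O)OC
F6 | step 14 | methyl 6α-{[(diethoxyphosphoryl)acetyl]oxy}-3-methoxy-1-oxoeudesma-2,4(15),11(13)-trien-12-oate | CCOP(=O)(OCC)CC(=O)O[C@@H]1[C@H]2C(=C)C(OC)=CC(=O)[C@]2(C)CC[C@H]1C(=C)C(=O)OC
F7 | step 14 | methyl 6α-{[2-(hydroxymethyl)prop-2-enoyl]oxy}-3-methoxy-1-oxoeudesma-2,4(15),11(13)-trien-12-oate | C=C(CO)C(=O)O[C@@H]1[C@H]2C(=C)C(OC)=CC(=O)[C@]2(C)CC[C@H]1C(=C)C(=O)OC
F8 | step 15 | bis(dimethylamine) adduct of 23 (13-dimethylamino ester and 3-dimethylamino-2-(silyloxymethyl)propanoate at O6) | CN(C)CC(CO[Si](C)(C)C(C)(C)C)C(=O)O[C@@H]1[C@H]2C(=C)C(OC)=CC(=O)[C@]2(C)CC[C@H]1C(CN(C)C)C(=O)OC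
F9 | step 15 | 1β-alcohol of F8 | CN(C)CC(CO[Si](C)(C)C(C)(C)C)C(=O)O[C@@H]1[C@H]2C(=C)C(OC)=C[C@@H](O)[C@]2(C)CC[C@H]1C(CN(C)C)C(=O)OC
F10 | step 15 | bis(trimethylammonium) diiodide of F9 | C[N+](C)(C)CC(CO[Si](C)(C)C(C)(C)C)C(=O)O[C@@H]1[C@H]2C(=C)C(OC)=C[C@@H](O)[C@]2(C)CC[C@H]1C(C[N+](C)(C)C)C(=O)OC.[I-].[I-]
A1 | alternative 1 | (2R,5R)-2-methyl-5-(prop-1-en-2-yl)cyclohexanone | C[C@@H]1CC[C@H](CC1=O)C(C)=C
A2 | alternative 1 | 3-oxoeudesma-4,11-diene (octalone) | C1C2=C(C)C(=O)CC[C@]2(C)CC[C@H]1C(C)=C
A3 | alternative 2 | germacra-1(10)E,4E,11(13)-trien-6α,12-olide | C=C1C(=O)O[C@@H]2/C=C(C)/CC/C=C(C)/CC[C@@H]12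
A4 | alternative 2 | 1β,10α-epoxygermacra-4E,11(13)-dien-6α,12-olide | C=C1C(=O)O[C@@H]2/C=C(C)/CC[C@H]3O[C@]3(C)CC[C@@H]12
A5 | alternative 2 | 1β-hydroxyeudesma-4(15),11(13)-dien-6α,12-olide | C=C1C(=O)O[C@@H]2[C@H]3C(=C)CC[C@@H](O)[C@]3(C)CC[C@@H]12
A6 | alternative 3 | methyl (Z)-2-(bromomethyl)-5-[1β,3β-bis(tert-butyldimethylsilyloxy)-5-formyl-10-methyl-4-methylidenecyclohexyl]pent-2-enoate (eudesmane numbering, ring B open at C6–C7) | O=C[C@H]1C(=C)[C@@H](O[Si](C)(C)C(C)(C)C)C[C@@H](O[Si](C)(C)C(C)(C)C)[C@]1(C)CC/C=C(\CBr)C(=O)OC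
A7 | alternative 3 | methyl 1β,3β-bis[(tert-butyldimethylsilyl)oxy]-6α-hydroxyeudesma-4(15),11(13)-dien-12-oate | O[C@@H]1[C@H]2C(=C)[C@@H](O[Si](C)(C)C(C)(C)C)C[C@@H](O[Si](C)(C)C(C)(C)C)[C@]2(C)CC[C@H]1C(=C)C(=O)OC
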